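You asked 4 things and wanted a quick number. I reckoned them from two readings, a rate constant and a split.

| flask | substrate | remark | time |
|---|---|---|---|
| ash | 10 mM | run made earlier |  |
| cedar | 5 mM | run made earlier |  |
| elm | 20 mM | run made earlier |  |
| theta | 10 mM | one stirred flow tank at steady state, fed with the mixture as stated, mean residence time 15 h |  |
| beta | 10 mM | plug flow through a tube for 15 h, no back-mixing | 15 h |
| alpha | 10 mM | a closed flask charged with all of it at once and left for 15 h | 15 h |

| run | time / h | target / % | substrate / % |
|---|---|---|---|
| ash | 2.00 | 2.5 | 72.8 |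
| ash | 5.00 | 5.4 | 45.0 |
| ash | 10.0 | 6.3 | 19.4 |
| ash | 15.0 | 6.7 | 8.9 |
| cedar | 1.50 | 1.6 | 78.8 |
| cedar | 4.00 | 3.5 | 52.0 |
| cedar | 8.00 | 5.4 | 27.5 |
| cedar | 12.0 | 6.4 | 14.7 |
| elm | 3.00 | 3.2 | 61.4 |
| elm | 6.00 | 4.7 | 38.5 |
| elm | 10.0 | 7.3 | 20.5 |
| elm | 12.0 | 7.4 | 14.5 |

(each reading ± 0.5 percentage points)

1. the set-up with the highest amount of target at the outlet or at the end, in percent of the substrate put in ("none" if the first two lie within 2 percentage points) (theta / beta / alpha / none)
2. amount of target at the outlet or at the end, in percent of the substrate put in, theta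
3. amount of target at the outlet or at the end, in percent of the substrate put in, beta
4. amount of target at the outlet or at the end, in percent of the substrate put in, alpha

- the stated concentrations are those of everything mixed, before any reaction; amounts are the same in each set-up
- the earlier runs were made in a closed, stirred flask

Substrate fell first order. I read k = 0.161 h⁻¹ in ash at 10 mM, 0.160 h⁻¹ in cedar at 5 mM and 0.161 h⁻¹ in elm at 20 mM. The last readings of the 3 runs gave 7.83% target per substrate used. I called this the split, the selectivity. It is a reading, and each point carries 0.5 percentage points.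

I balanced substrate, with kτ = 2.42:

target = split × substrate used

beta, alpha: used = 1 − exp(−kτ), target 7.13%

theta: fed − c(substrate) = kτ·c(substrate), target 5.54%

So my tube and flask tied.

The forecast gave 5.6% for theta, 7.1% for beta, 7.1% for alpha, and best none: “Tube and flask tie, so the best is "none".” My theta figure was lower.

The simulation gave 5.85% for theta, 7.54% for beta, 7.54% for alpha, and best none. The forecast held.

    intermediate A ⇌ intermediate C (K = 2.80, k = 2.10 × 10⁻⁴ s⁻¹)
    substrate → target (k = 3.70 × 10⁻⁶ s⁻¹)
    substrate → intermediate A (k = 4.10 × 10⁻⁵ s⁻¹)
    intermediate A ⇌ intermediate B (K = 2.70, k = 6.20 × 10⁻⁵ s⁻¹)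

In beta, substrate went to intermediate A 11 times as fast as to target at the start, a split of 8.28%. Beta also held 41.0% intermediate C at 15.0 h, which the number doesn't show, yet the steps past intermediate A made no difference to its target. My split on the 91.1% used in beta gave 7.13%.

For beta read at 6.0 h, the split gave 4.85%. The computed flask gave 5.13%.

The runs were generated by integration with constants of no real substance; the scatter is artificial.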